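The earlier runs and the new flask were generated by integration with constants of no real substance, noise included.

In a closed, stirred flask at constant temperature, catalyst turns substrate into intermediate, and intermediate with partner gives target, perhaps reversibly; each precatalyst costs one partner to become catalyst.

| setting | dawn | autumn | spring | delta | gamma | beta | alpha |
|---|---|---|---|---|---|---|---|
| substrate | 0.20 M | 0.20 M | 0.39 M | 0.40 M | 0.20 M | 0.20 M | 0.30 M |
| partner | 0.90 equiv | 0.90 equiv | 0.90 equiv | 2.70 equiv | 0.900 equiv | 1.80 equiv | 0.900 equiv |
| precatalyst | 1.3 mol% | 3.8 mol% | 5 mol% | 5 mol% | 5 mol% | 1.5 mol% | 5 mol% |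
| remark | run made earlier | run made earlier | run made earlier |  |  |  |  |
| time |  |  |  | 5.0 d | 5.0 d | 5.0 d | 5.0 d |

- dawn (time / d: target / %): 0.417: 1.5; 0.833: 11.2; 1.25: 20.3; 1.67: 26.8; 2.00: 30.5; 2.50: 33.9
- autumn (time / d: target / %): 0.417: 8.9; 0.833: 27.0; 1.25: 33.4; 1.67: 36.3; 2.00: 37.0; 2.50: 37.0
- spring (time / d: target / %): 0.208: 19.1; 0.625: 46.2; 1.25: 47.0; 1.67: 47.6; 2.50: 47.6

(standard deviation of a reading: 0.5 percentage points)

* the flasks put in order of amount of target, in percent of the substrate charged, best first, at 5.0 d (delta / gamma / beta / alpha)
* the same order at 12 h (delta / gamma / beta / alpha)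
* the amount of target, in percent of the substrate charged of the flask you put first, at 5.0 d
* the amount of target, in percent of the substrate charged of the flask you put last, at 5.0 d

- steps thought possible: partner + catalyst + intermediate <-> catalyst + target; substrate + catalyst -> catalyst + intermediate; partner + precatalyst -> catalyst + spent reagent

Autumn reads 37.0% at 2.00 d and 37.0% at 2.50 d, so its readings have levelled, and spring's level at 47.6%, while dawn's are still rising. We take the substrate as used up and read the stops as a balance. Counting target, intermediate and free partner in M, and taking one partner as gone per precatalyst charged, target divided by intermediate times partner reads 5.97 /M in autumn and 6.23 /M in spring. Their mean, 6.10 /M, is our holding ratio K (the equilibrium constant).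

With free partner b, the target share is Kb over one plus Kb, but b depends on that share, so we go round. For delta, ignoring the partner that target takes gives 86.6%. Putting that back gives 81.3%, and once more 81.8%.

The forecast reads “At 5 d all four flasks should be at equilibrium”: delta > beta > alpha > gamma at 5.0 d, delta > alpha > gamma > beta at 12 h, top 81.7% (79.5% to 83.5%), low 37% (36% to 38%).

The flasks give delta > beta > alpha > gamma and delta > alpha > gamma > beta, with top 81.3% and low 36.5%, so the forecast held.

    partner + catalyst + intermediate ⇌ catalyst + target (K = 5.90 /M, k = 0.970 /M²/min)
    substrate + catalyst → catalyst + intermediate (k = 2.10 /M/min)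
    partner + precatalyst → catalyst + spent reagent (k = 0.00500 /M/min)

Delta stops short because target falls back to intermediate and partner: without that back reaction it gives 100%, not 81.3%. More time adds nothing to delta.

Take gamma's recipe with 0.34 M of substrate. Starting the round with K from spring's reading of 47.6% as the target share gives 43.7%, then 46.1%; successive rounds swing down and up, so we take the middle of these two, 44.9%. That flask gives 44.7%.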